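Eudesmane numbering: ring A is C1–C5/C10, ring B is C5–C10, C11 is the exocyclic carbinol. Everything rests on disconnecting ring B at C7–C8 by a Prins cyclisation with water capture, which exploits the 1,3-dioxygen pattern of ring B (ketone oxygen on C8, hydroxyl on C11, both flanking C7): in one operation the C8 aldehyde carbon is attacked by the prenyl C7=C11 double bond and water quenches the C11 cation, closing ring B and installing both oxygens. The precursor is a trans-1,2-disubstituted ring A cyclohexene carrying C10–CH2–CHO and C5–prenyl, made from 3-methylcyclohexenone by enantioselective conjugate addition and enolate prenylation.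

Key step: step 6

Assumption: (2R)-2-methylbutanoic acid (18) is bought enantiopure, and the enantiomer of the chiral NHC ligand in step 1 is the one that delivers the (3S) quaternary carbon drawn for 5 and 6.

Step 1
Reactants: 1 3-methylcyclohex-2-en-1-one; 2 ethynyl(trimethyl)silane; 3 1-bromo-3-methylbut-2-ene (prenyl bromide)
Product: 6 (2R,3S)-3-methyl-2-(3-methylbut-2-en-1-yl)-3-[1-(trimethylsilyl)ethenyl]cyclohexan-1-one, via vinylalane 4 (not isolated), via aluminium enolate 5 (not isolated)
Conditions: 2, i-Bu2AlH, hexane/THF, 55 °C; then 1, CuCl2·2H2O (5 mol %), chiral sulfonate-bearing imidazolinium salt (NHC precursor, 6 mol %), THF, −15 °C; then MeLi, then 3, DMPU, −78 → 0 °C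
Reagents that add atoms: none
Why: Hydroalumination of 2 gives the 1-silylvinylalane 4, its copper–NHC-catalysed asymmetric conjugate addition to 1 sets the quaternary C10, and the aluminium enolate 5, activated as its lithium aluminate, should undergo enolate C-alkylation by 3 at C5 on the face anti to the bulky 1-silylvinyl group, so that the prenyl group and the C9 precursor end up trans.

Step 2
Reactants: 6 (2R,3S)-3-methyl-2-(3-methylbut-2-en-1-yl)-3-[1-(trimethylsilyl)ethenyl]cyclohexan-1-one
Product: 7 (5S,6R)-5-methyl-6-(3-methylbut-2-en-1-yl)-5-[1-(trimethylsilyl)ethenyl]cyclohex-1-en-1-yl trifluoromethanesulfonate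
Conditions: LiN(i-Pr)2, THF, −78 °C; PhNTf2, −78 → 0 °C
Reagents that add atoms: N-phenylbis(trifluoromethanesulfonimide), FC(F)(F)S(=O)(=O)N(c1ccccc1)S(=O)(=O)C(F)(F)F
Why: Kinetic deprotonation should occur at the unhindered C3 methylene rather than at the tertiary C5 next to the quaternary C10, and O-triflation of that enolate (regioselective enol triflate formation) gives the C3=C4 enol triflate without touching the C5 stereocentre.

Step 3
Reactants: 7 (5S,6R)-5-methyl-6-(3-methylbut-2-en-1-yl)-5-[1-(trimethylsilyl)ethenyl]cyclohex-1-en-1-yl trifluoromethanesulfonate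
Product: 8 {1-[(1S,2S)-1,3-dimethyl-2-(3-methylbut-2-en-1-yl)cyclohex-3-en-1-yl]ethenyl}(trimethyl)silane
Conditions: MeMgBr, Fe(acac)3 (5 mol %), THF/NMP, −30 → 0 °C
Reagents that add atoms: methylmagnesium bromide, C[Mg]Br
Why: Iron-catalysed Kumada-type cross-coupling of the alkenyl triflate with the methyl Grignard reagent installs the C4 methyl and fixes the C3=C4 double bond, while the vinylsilane and the prenyl alkene are inert.

Step 4
Reactants: 8 {1-[(1S,2S)-1,3-dimethyl-2-(3-methylbut-2-en-1-yl)cyclohex-3-en-1-yl]ethenyl}(trimethyl)silane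
Product: 9 2-[(1S,2S)-1,3-dimethyl-2-(3-methylbut-2-en-1-yl)cyclohex-3-en-1-yl]-2-(trimethylsilyl)ethan-1-ol
Conditions: 9-BBN, THF, 0 → 50 °C; then H2O2, NaOH (aq), 0 °C
Reagents that add atoms: hydrogen peroxide, OO
Why: Anti-Markovnikov hydroboration–oxidation with 9-BBN should select the 1,1-disubstituted vinylsilane over the two trisubstituted alkenes and place the hydroxyl on the terminal carbon (C8), the new silyl-bearing centre C9 being formed as an inconsequential mixture that is erased in step 6.

Step 5
Reactants: 9 2-[(1S,2S)-1,3-dimethyl-2-(3-methylbut-2-en-1-yl)cyclohex-3-en-1-yl]-2-(trimethylsilyl)ethan-1-ol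
Product: 10 2-[(1S,2S)-1,3-dimethyl-2-(3-methylbut-2-en-1-yl)cyclohex-3-en-1-yl]-2-(trimethylsilyl)acetaldehyde
Conditions: Dess–Martin periodinane, pyridine, CH2Cl2, 0 °C; used crude
Reagents that add atoms: none
Why: Buffered Dess–Martin oxidation converts the primary alcohol into the α-silyl aldehyde under neutral conditions that leave the three alkenes and the labile C–Si bond intact.

Step 6
Reactants: 10 2-[(1S,2S)-1,3-dimethyl-2-(3-methylbut-2-en-1-yl)cyclohex-3-en-1-yl]-2-(trimethylsilyl)acetaldehyde
Product: 12 (4aR,8aR)-3-(2-hydroxypropan-2-yl)-5,8a-dimethyl-1,2,3,4,4a,7,8,8a-octahydronaphthalen-2-ol, via aldehyde 11 (not isolated)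
Conditions: H2SO4 (0.25 M aq)/acetone, 45 °C
Reagents that add atoms: water, O
Why: Acid first removes the α-silyl group through the enol to unveil aldehyde 11, whose protonated carbonyl carbon C8 is attacked by C7 of the prenyl double bond through a chair transition state with both tethers equatorial on ring A, and the tertiary C11 cation is captured by water. The closest known reaction type is the Prins (carbonyl-ene) cyclisation with hydration that turns citronellal into p-menthane-3,8-diol. Ring B closes in a 6-exo-trig mode with respect to both the carbonyl group and the alkene. The new centres C7 and C8 are set by the chair transition state but both become sp2 in step 7, so their configuration is inconsequential; C5 and C10 cannot be scrambled because the aldehyde α-carbon C9 is a methylene next to the quaternary C10. The step needs the prenyl alkene to react in preference to the ring A C3=C4 alkene, which the unstrained six-membered chair closure secures against a bridged bicyclo[2.2.2]octane alternative, and it needs water capture instead of proton loss, which the dilute aqueous medium secures.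

Step 7
Reactants: 12 (4aR,8aR)-3-(2-hydroxypropan-2-yl)-5,8a-dimethyl-1,2,3,4,4a,7,8,8a-octahydronaphthalen-2-ol
Product: 14 (4aR,8aR)-3-(2-hydroxypropan-2-yl)-5,8a-dimethyl-4a,7,8,8a-tetrahydronaphthalen-2(1H)-one, via hydroxy ketone 13 (not isolated)
Conditions: IBX (4 equiv), DMSO, 25 °C, then 75 °C
Reagents that add atoms: none
Why: IBX oxidises the secondary C8 alcohol to ketone 13 and on heating dehydrogenates it (IBX-mediated ketone dehydrogenation) to the enone, where only C6=C7 unsaturation is possible because the other α-carbon C9 adjoins the quaternary C10 and the tertiary C11 alcohol cannot be oxidised.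

Step 8
Reactants: 14 (4aR,8aR)-3-(2-hydroxypropan-2-yl)-5,8a-dimethyl-4a,7,8,8a-tetrahydronaphthalen-2(1H)-one
Product: 15 (4aR,5S,6R,8aR)-5,6-dihydroxy-3-(2-hydroxypropan-2-yl)-5,8a-dimethyl-4a,5,6,7,8,8a-hexahydronaphthalen-2(1H)-one
Conditions: OsO4 (2 mol %), NMO, acetone/H2O, 0 °C → rt
Reagents that add atoms: osmium tetroxide, O=[Os](=O)(=O)=O; N-methylmorpholine N-oxide, C[N+]1([O-])CCOCC1; water, O
Why: Catalytic osmium tetroxide syn-dihydroxylation should pick the electron-rich trisubstituted C3=C4 alkene over the hindered electron-poor enone and attack the α face opposite the axial C10 methyl of the trans-fused bicycle, which sets C4 (hydroxyl α, methyl β) and gives the 3α,4α-diol.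

Step 9
Reactants: 15 (4aR,5S,6R,8aR)-5,6-dihydroxy-3-(2-hydroxypropan-2-yl)-5,8a-dimethyl-4a,5,6,7,8,8a-hexahydronaphthalen-2(1H)-one
Product: 16 (4aR,5S,8aR)-5-hydroxy-3-(2-hydroxypropan-2-yl)-5,8a-dimethyl-4a,5,8,8a-tetrahydronaphthalene-2,6(1H,7H)-dione
Conditions: IBX, DMSO, 25 °C
Reagents that add atoms: none
Why: Hypervalent-iodine alcohol oxidation with IBX at room temperature converts the only secondary alcohol (C3) into the ketone without glycol cleavage and leaves both tertiary alcohols untouched.

Step 10
Reactants: 16 (4aR,5S,8aR)-5-hydroxy-3-(2-hydroxypropan-2-yl)-5,8a-dimethyl-4a,5,8,8a-tetrahydronaphthalene-2,6(1H,7H)-dione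
Product: 17 (4aR,5S,6S,8aR)-5,6-dihydroxy-3-(2-hydroxypropan-2-yl)-5,8a-dimethyl-4a,5,6,7,8,8a-hexahydronaphthalen-2(1H)-one
Conditions: NaBH4, CH2Cl2/MeOH, −78 °C
Reagents that add atoms: none
Why: In this low-temperature borohydride reduction the activated saturated α-hydroxy ketone should react much faster than the hindered conjugated enone, and axial hydride delivery on the α face, away from the axial C4 methyl, gives the equatorial 3β alcohol and so the trans-3,4-diol.

Step 11
Reactants: 17 (4aR,5S,6S,8aR)-5,6-dihydroxy-3-(2-hydroxypropan-2-yl)-5,8a-dimethyl-4a,5,6,7,8,8a-hexahydronaphthalen-2(1H)-one; 18 (2R)-2-methylbutanoic acid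
Product: 19 (1S,2S,4aR,8aR)-1-hydroxy-7-(2-hydroxypropan-2-yl)-1,4a-dimethyl-6-oxo-1,2,3,4,4a,5,6,8a-octahydronaphthalen-2-yl (2R)-2-methylbutanoate
Conditions: DCC, DMAP (cat.), CH2Cl2, 0 °C → rt
Reagents that add atoms: none
Why: Steglich esterification should acylate only the secondary C3 hydroxyl, since both tertiary alcohols are unreactive under these conditions, and the α-stereocentre of the acid is retained.

Compound list
1 | 3-methylcyclohex-2-en-1-one | CC1=CC(=O)CCC1 | starting material
2 | ethynyl(trimethyl)silane | C#C[Si](C)(C)C | starting material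
3 | 1-bromo-3-methylbut-2-ene | CC(C)=CCBr | starting material
4 | bis(2-methylpropyl)[1-(trimethylsilyl)ethenyl]alumane | C=C([Si](C)(C)C)[Al](CC(C)C)CC(C)C | intermediate
5 | bis(2-methylpropyl)({(3S)-3-methyl-3-[1-(trimethylsilyl)ethenyl]cyclohex-1-en-1-yl}oxy)alumane | C1CC[C@](C)(C(=C)[Si](C)(C)C)C=C1O[Al](CC(C)C)CC(C)C | intermediate
6 | (2R,3S)-3-methyl-2-(3-methylbut-2-en-1-yl)-3-[1-(trimethylsilyl)ethenyl]cyclohexan-1-one | C1CC[C@](C)(C(=C)[Si](C)(C)C)[C@@H](CC=C(C)C)C1=O | intermediate
7 | (5S,6R)-5-methyl-6-(3-methylbut-2-en-1-yl)-5-[1-(trimethylsilyl)ethenyl]cyclohex-1-en-1-yl trifluoromethanesulfonate | C1CC[C@](C)(C(=C)[Si](C)(C)C)[C@@H](CC=C(C)C)C=1OS(=O)(=O)C(F)(F)F | intermediate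
8 | {1-[(1S,2S)-1,3-dimethyl-2-(3-methylbut-2-en-1-yl)cyclohex-3-en-1-yl]ethenyl}(trimethyl)silane | C1CC[C@](C)(C(=C)[Si](C)(C)C)[C@@H](CC=C(C)C)C=1C | intermediate
9 | 2-[(1S,2S)-1,3-dimethyl-2-(3-methylbut-2-en-1-yl)cyclohex-3-en-1-yl]-2-(trimethylsilyl)ethan-1-ol (both epimers at the silyl-bearing carbon) | C1CC[C@](C)(C(CO)[Si](C)(C)C)[C@@H](CC=C(C)C)C=1C | intermediate
10 | 2-[(1S,2S)-1,3-dimethyl-2-(3-methylbut-2-en-1-yl)cyclohex-3-en-1-yl]-2-(trimethylsilyl)acetaldehyde (both epimers at the silyl-bearing carbon) | C1CC[C@](C)(C(C=O)[Si](C)(C)C)[C@@H](CC=C(C)C)C=1C | intermediate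
11 | 2-[(1R,2R)-1,3-dimethyl-2-(3-methylbut-2-en-1-yl)cyclohex-3-en-1-yl]acetaldehyde | C1CC[C@](C)(CC=O)[C@@H](CC=C(C)C)C=1C | intermediate
12 | (4aR,8aR)-3-(2-hydroxypropan-2-yl)-5,8a-dimethyl-1,2,3,4,4a,7,8,8a-octahydronaphthalen-2-ol (C2 and C3 as formed) | C1CC[C@]2(C)CC(O)C(C(C)(C)O)C[C@H]2C=1C | intermediate
13 | (4aR,8aR)-3-(2-hydroxypropan-2-yl)-5,8a-dimethyl-3,4,4a,7,8,8a-hexahydronaphthalen-2(1H)-one (C3 as formed) | C1CC[C@]2(C)CC(=O)C(C(C)(C)O)C[C@H]2C=1C | intermediate
14 | (4aR,8aR)-3-(2-hydroxypropan-2-yl)-5,8a-dimethyl-4a,7,8,8a-tetrahydronaphthalen-2(1H)-one | C1CC[C@]2(C)CC(=O)C(C(C)(C)O)=C[C@H]2C=1C | intermediate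
15 | (4aR,5S,6R,8aR)-5,6-dihydroxy-3-(2-hydroxypropan-2-yl)-5,8a-dimethyl-4a,5,6,7,8,8a-hexahydronaphthalen-2(1H)-one | O[C@@H]1CC[C@]2(C)CC(=O)C(C(C)(C)O)=C[C@H]2[C@]1(C)O | intermediate
16 | (4aR,5S,8aR)-5-hydroxy-3-(2-hydroxypropan-2-yl)-5,8a-dimethyl-4a,5,8,8a-tetrahydronaphthalene-2,6(1H,7H)-dione | O=C1CC[C@]2(C)CC(=O)C(C(C)(C)O)=C[C@H]2[C@]1(C)O | intermediate
17 | (4aR,5S,6S,8aR)-5,6-dihydroxy-3-(2-hydroxypropan-2-yl)-5,8a-dimethyl-4a,5,6,7,8,8a-hexahydronaphthalen-2(1H)-one | O[C@H]1CC[C@]2(C)CC(=O)C(C(C)(C)O)=C[C@H]2[C@]1(C)O | intermediate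
18 | (2R)-2-methylbutanoic acid | CC[C@@H](C)C(=O)O | starting material
19 | (1S,2S,4aR,8aR)-1-hydroxy-7-(2-hydroxypropan-2-yl)-1,4a-dimethyl-6-oxo-1,2,3,4,4a,5,6,8a-octahydronaphthalen-2-yl (2R)-2-methylbutanoate | CC[C@@H](C)C(=O)O[C@H]1CC[C@]2(C)CC(=O)C(C(C)(C)O)=C[C@H]2[C@]1(C)O | target

Total step count: 11. Longest linear sequence: 11 steps (1 to 19); all other inputs are purchased.

Steps most likely to fail

Step 1. C-alkylation of the congested aluminate enolate may be slow, with protonation or O-alkylation competing, and facial discrimination at C5 between the methyl side and the silylvinyl side may be incomplete, which would erode the trans relationship that the ring fusion depends on. The fallback sets out from 1 and 2 and comes back at 6. The conjugate addition is run as in step 1, but enolate 5 is quenched with Me3SiOTf/Et3N and the trimethylsilyl enol ether F1 is isolated. A Tsuji–Trost prenylation (Pd2(dba)3 as zerovalent palladium source, dppe, prenyl methyl carbonate, THF, 60 °C) then forms the C5–C6 bond by attack of the liberated enolate on the unsubstituted terminus of a π-prenylpalladium cation, again anti to the silylvinyl group. Ketone 6 obtained this way can in addition be equilibrated at C5, which is α to the carbonyl (NaOMe, MeOH).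

Step 6. The cationic closure may be diverted by proton loss from the C11 cation to an isopropenyl alcohol, by acetal formation between the product diol and unreacted aldehyde, or by protonation of the ring A alkene. The fallback sets out from 10 and comes back at 13. Compound 10 is desilylated on wet silica gel and aldehyde 11 is isolated. NH2OH·HCl/pyridine gives the oxime F2. NaOCl (CH2Cl2/H2O, 0 °C) generates the nitrile oxide, which should add intramolecularly to the prenyl double bond and give the ring B-fused isoxazoline F3, forming the same C7–C8 bond and the O–C11 bond under neutral conditions. Mo(CO)6 in MeCN/H2O at 80 °C cleaves the N–O bond and hydrolyses the imine to hydroxy ketone 13, which is isolated and dehydrogenated with IBX as in step 7.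

Step 7. Enolisation toward the congested C7 may be slow, so that dehydrogenation stalls at ketone 13 or is overtaken by loss of the tertiary C11 hydroxyl on prolonged heating. The fallback sets out from 12 and comes back at 14. Diol 12 is oxidised with IBX at room temperature only and 13 is isolated. Me3SiOTf/Et3N gives the bis-silyl compound F4, which carries the C7=C8 silyl enol ether and the C11 silyl ether; the regioisomeric C8=C9 enol ether cannot eliminate and returns 13 on work-up. Pd(OAc)2 in MeCN (Saegusa–Ito oxidation with divalent palladium) gives the enone silyl ether F5, and K2CO3/MeOH removes the silyl group to give 14.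

Further compounds
F1 | step 1 | trimethyl({(3S)-3-methyl-3-[1-(trimethylsilyl)ethenyl]cyclohex-1-en-1-yl}oxy)silane | C1CC[C@](C)(C(=C)[Si](C)(C)C)C=C1O[Si](C)(C)C
F2 | step 6 | 2-[(1R,2R)-1,3-dimethyl-2-(3-methylbut-2-en-1-yl)cyclohex-3-en-1-yl]acetaldehyde oxime | C1CC[C@](C)(CC=NO)[C@@H](CC=C(C)C)C=1C
F3 | step 6 | ring B-fused 5,5-dimethyl-2-isoxazoline of the (4aR,8aR)-5,8a-dimethyloctalin (C8=N–O–C11, hydrogen on C7) | C1CC[C@]2(C)CC3=NOC(C)(C)C3C[C@H]2C=1C
F4 | step 7 | {[(4aR,8aR)-5,8a-dimethyl-3-{2-[(trimethylsilyl)oxy]propan-2-yl}-1,4,4a,7,8,8a-hexahydronaphthalen-2-yl]oxy}(trimethyl)silane | C1CC[C@]2(C)CC(O[Si](C)(C)C)=C(C(C)(C)O[Si](C)(C)C)C[C@H]2C=1C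
F5 | step 7 | (4aR,8aR)-5,8a-dimethyl-3-{2-[(trimethylsilyl)oxy]propan-2-yl}-4a,7,8,8a-tetrahydronaphthalen-2(1H)-one | C1CC[C@]2(C)CC(=O)C(C(C)(C)O[Si](C)(C)C)=C[C@H]2C=1C
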